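**Retrosynthetic overview**

1. Numbering: C1 is the CH2 on the 4-hydroxy-3-methoxyphenyl ring, C7 the CH2 on the 4-hydroxy-3,5-dimethoxyphenyl ring. The target is the syn (3R,5S)-3,5-diacetate; no ring is formed anywhere in the route, and both arenes are bought.
2. Target ⇐ hydrogenolysis of two aryl benzyl ethers ⇐ diacetylation ⇐ syn-(3R,5S)-diol.
3. Key disconnection C3–C4: the syn-diol ⇐ α-lithiated 2,4,6-triisopropylbenzoate of the C1–C3 3-arylpropanol (C3 set by sparteine) + (R)-1,2-bis(pinacol boronate) of the C4–C7 arylbutene. A 1,2-metallate rearrangement forms the bond; both C–B bonds are then oxidised in the same flask.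
4. Enabling feature: the acyclic C3(O)–C4H2–C5(O) triad, two secondary carbinol carbons that each carry one H and flank an unsubstituted CH2. Each C–O bond can therefore be carried as a C–B bond, so C4–C5 is the diboration adduct of a terminal alkene and C3 is the oxygen-bearing carbon of a primary alcohol.
5. Fragments: the benzoate comes from dihydroconiferyl alcohol in two steps; the bis(boronate) from 4-bromo-2,6-dimethoxyphenol by benzylation, Negishi butenylation and enantioselective diboration.

Key step: step 6

Assumption: in step 5 the TADDOL-derived phosphonite ligand is used as whichever antipode delivers the (2R)-bis(boronic ester); the route fixes the product configuration, not the ligand descriptor.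

**Route**

Step 1
Reactants: 1 3-(4-hydroxy-3-methoxyphenyl)propan-1-ol
Product: 2 3-[4-(benzyloxy)-3-methoxyphenyl]propan-1-ol
Conditions: BnBr, K2CO3, acetone, reflux
Reagents that add atoms: benzyl bromide, BrCc1ccccc1
Why: Williamson etherification in which K2CO3 deprotonates only the phenol, so the aryl oxygen should be benzylated and the primary alcohol left free.

Step 2
Reactants: 2 3-[4-(benzyloxy)-3-methoxyphenyl]propan-1-ol
Product: 3 3-[4-(benzyloxy)-3-methoxyphenyl]propyl 2,4,6-triisopropylbenzoate
Conditions: 2,4,6-(i-Pr)3C6H2COCl, Et3N, DMAP (cat.), CH2Cl2, reflux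
Reagents that add atoms: 2,4,6-triisopropylbenzoyl chloride, CC(C)c1cc(C(C)C)c(C(=O)Cl)c(C(C)C)c1
Why: DMAP-catalysed esterification (nucleophilic acyl substitution) of the only free hydroxyl, installing the hindered benzoate that later directs α-lithiation, resists carbonyl attack by s-BuLi and serves as the leaving group in step 6.

Step 3
Reactants: 4 4-bromo-2,6-dimethoxyphenol
Product: 5 2-(benzyloxy)-5-bromo-1,3-dimethoxybenzene
Conditions: BnBr, K2CO3, DMF, 60 °C
Reagents that add atoms: benzyl bromide, BrCc1ccccc1
Why: Williamson etherification of a hindered but acidic phenol, for which a polar solvent and gentle heating should suffice.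

Step 4
Reactants: 5 2-(benzyloxy)-5-bromo-1,3-dimethoxybenzene; 6 but-3-en-1-ylzinc bromide
Product: 7 2-(benzyloxy)-5-(but-3-en-1-yl)-1,3-dimethoxybenzene
Conditions: Pd(OAc)2 (cat.), SPhos (cat.), THF, 50 °C
Reagents that add atoms: none
Why: Negishi cross-coupling of an aryl bromide with a primary alkylzinc halide, in which the bulky biarylphosphine should favour reductive elimination over β-hydride elimination so that the terminal alkene stays in place.

Step 5
Reactants: 7 2-(benzyloxy)-5-(but-3-en-1-yl)-1,3-dimethoxybenzene
Product: 8 2,2'-{(2R)-4-[4-(benzyloxy)-3,5-dimethoxyphenyl]butane-1,2-diyl}bis(4,4,5,5-tetramethyl-1,3,2-dioxaborolane)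
Conditions: Pt(dba)3 (cat.), 3,5-diisopropylphenyl-TADDOL phenylphosphonite (cat., antipode as assumed above), B2pin2, THF, 60 °C
Reagents that add atoms: bis(pinacolato)diboron, CC1(C)OB(OC1(C)C)B1OC(C)(C)C(C)(C)O1
Why: Platinum-catalysed enantioselective 1,2-diboration of a monosubstituted alkene (B–B oxidative addition to zerovalent platinum, alkene insertion into Pt–B, reductive elimination), in which the chiral phosphonite on platinum controls the face of insertion and so sets the C–B stereocentre that becomes C5.

Step 6
Reactants: 3 3-[4-(benzyloxy)-3-methoxyphenyl]propyl 2,4,6-triisopropylbenzoate; 8 2,2'-{(2R)-4-[4-(benzyloxy)-3,5-dimethoxyphenyl]butane-1,2-diyl}bis(4,4,5,5-tetramethyl-1,3,2-dioxaborolane)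
Product: 12 (3R,5S)-1-[4-(benzyloxy)-3-methoxyphenyl]-7-[4-(benzyloxy)-3,5-dimethoxyphenyl]heptane-3,5-diol, via lithiated benzoate 9 (not isolated), via lithium boronate complex 10 (not isolated), via bis(boronic ester) 11 (not isolated)
Conditions: 3, s-BuLi, (−)-sparteine, Et2O, −78 °C; then 8, −78 °C to reflux; then aq. NaOH, H2O2, THF, 0 °C to rt
Reagents that add atoms: hydrogen peroxide, OO
Why: (−)-Sparteine-bound s-BuLi removes the pro-S hydrogen next to the benzoate oxygen of 3 to give the configurationally stable (S)-lithiated benzoate 9, which adds with retention to the less hindered primary boron of 8 to form boronate complex 10; on warming, C4 migrates from boron to C3 anti to the departing benzoate (1,2-metallate rearrangement with inversion at C3), which forms the C3–C4 bond and gives bis(boronic ester) 11, and alkaline H2O2 then converts both C–B bonds into C–O bonds with retention. The closest known reaction type is the reagent-controlled lithiation–borylation homologation of boronic esters (a Matteson-type 1,2-migration), which has been used in this way on the primary boron of 1,2-bis(boronic esters) from terminal alkenes to reach 1,3-diols. No ring is closed. The new stereocentre C3 is set by the chiral diamine alone (retention, then inversion, then retention should give 3R), while C5 comes unchanged from 8, so the syn (3R,5S) relationship follows from pairing (−)-sparteine with (R)-8 and not from substrate induction. The step needs site selectivity between the two borons, secured by the primary-against-secondary steric difference (the secondary boron sits on the carbon that carries the 2-arylethyl chain), and chemoselective α-lithiation of the ester, secured by coordination of the base to the benzoate carbonyl at −78 °C in Et2O, which should outpace benzylic or ring lithiation, while the triisopropylaryl group shields the carbonyl. Because the two partners are enantioenriched independently, the minor enantiomer of either should end up mainly in the anti diastereomer, which is removed by chromatography, so 12 should be close to enantiopure.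

Step 7
Reactants: 12 (3R,5S)-1-[4-(benzyloxy)-3-methoxyphenyl]-7-[4-(benzyloxy)-3,5-dimethoxyphenyl]heptane-3,5-diol
Product: 13 (3R,5S)-1-[4-(benzyloxy)-3-methoxyphenyl]-7-[4-(benzyloxy)-3,5-dimethoxyphenyl]heptane-3,5-diyl diacetate
Conditions: Ac2O, pyridine, DMAP (cat.), CH2Cl2, rt
Reagents that add atoms: acetic anhydride, CC(=O)OC(C)=O
Why: DMAP-catalysed O-acylation of both secondary alcohols, which breaks no C–O bond at a stereocentre and so should leave the configuration untouched.

Step 8
Reactants: 13 (3R,5S)-1-[4-(benzyloxy)-3-methoxyphenyl]-7-[4-(benzyloxy)-3,5-dimethoxyphenyl]heptane-3,5-diyl diacetate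
Product: 14 (3R,5S)-1-(4-hydroxy-3-methoxyphenyl)-7-(4-hydroxy-3,5-dimethoxyphenyl)heptane-3,5-diyl diacetate
Conditions: H2 (1 atm), Pd/C, EtOAc, rt
Reagents that add atoms: none
Why: Catalytic hydrogenolysis of the two aryl benzyl ethers under neutral conditions, to which secondary alkyl acetates and the electron-rich arenes should be inert, so both phenols are freed without touching the stereocentres.

**Compound list**

1 | 3-(4-hydroxy-3-methoxyphenyl)propan-1-ol (dihydroconiferyl alcohol) | COc1cc(CCCO)ccc1O | starting material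
2 | 3-[4-(benzyloxy)-3-methoxyphenyl]propan-1-ol | COc1cc(CCCO)ccc1OCc1ccccc1 | intermediate
3 | 3-[4-(benzyloxy)-3-methoxyphenyl]propyl 2,4,6-triisopropylbenzoate | COc1cc(CCCOC(=O)c2c(C(C)C)cc(C(C)C)cc2C(C)C)ccc1OCc1ccccc1 | intermediate
4 | 4-bromo-2,6-dimethoxyphenol | COc1cc(Br)cc(OC)c1O | starting material
5 | 2-(benzyloxy)-5-bromo-1,3-dimethoxybenzene | COc1cc(Br)cc(OC)c1OCc1ccccc1 | intermediate
6 | but-3-en-1-ylzinc bromide (solution in THF) | C=CCC[Zn]Br | starting material
7 | 2-(benzyloxy)-5-(but-3-en-1-yl)-1,3-dimethoxybenzene | C=CCCc1cc(OC)c(OCc2ccccc2)c(OC)c1 | intermediate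
8 | 2,2'-{(2R)-4-[4-(benzyloxy)-3,5-dimethoxyphenyl]butane-1,2-diyl}bis(4,4,5,5-tetramethyl-1,3,2-dioxaborolane) | CC1(C)OB(C[C@H](CCc2cc(OC)c(OCc3ccccc3)c(OC)c2)B2OC(C)(C)C(C)(C)O2)OC1(C)C | intermediate
9 | (1S)-3-[4-(benzyloxy)-3-methoxyphenyl]-1-lithiopropyl 2,4,6-triisopropylbenzoate (sparteine on lithium not drawn) | COc1cc(CC[C@H]([Li])OC(=O)c2c(C(C)C)cc(C(C)C)cc2C(C)C)ccc1OCc1ccccc1 | intermediate
10 | lithium {(1S)-3-[4-(benzyloxy)-3-methoxyphenyl]-1-[(2,4,6-triisopropylbenzoyl)oxy]propyl}{(2R)-4-[4-(benzyloxy)-3,5-dimethoxyphenyl]-2-(4,4,5,5-tetramethyl-1,3,2-dioxaborolan-2-yl)butyl}(pinacolato)borate | COc1cc(CC[C@@H](OC(=O)c2c(C(C)C)cc(C(C)C)cc2C(C)C)[B-]2(C[C@H](CCc3cc(OC)c(OCc4ccccc4)c(OC)c3)B3OC(C)(C)C(C)(C)O3)OC(C)(C)C(C)(C)O2)ccc1OCc1ccccc1.[Li+] | intermediate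
11 | 2,2'-{(3R,5S)-1-[4-(benzyloxy)-3-methoxyphenyl]-7-[4-(benzyloxy)-3,5-dimethoxyphenyl]heptane-3,5-diyl}bis(4,4,5,5-tetramethyl-1,3,2-dioxaborolane) | COc1cc(CC[C@H](C[C@H](CCc2cc(OC)c(OCc3ccccc3)c(OC)c2)B2OC(C)(C)C(C)(C)O2)B2OC(C)(C)C(C)(C)O2)ccc1OCc1ccccc1 | intermediate
12 | (3R,5S)-1-[4-(benzyloxy)-3-methoxyphenyl]-7-[4-(benzyloxy)-3,5-dimethoxyphenyl]heptane-3,5-diol | COc1cc(CC[C@H](C[C@H](CCc2cc(OC)c(OCc3ccccc3)c(OC)c2)O)O)ccc1OCc1ccccc1 | intermediate
13 | (3R,5S)-1-[4-(benzyloxy)-3-methoxyphenyl]-7-[4-(benzyloxy)-3,5-dimethoxyphenyl]heptane-3,5-diyl diacetate | COc1cc(CC[C@H](C[C@H](CCc2cc(OC)c(OCc3ccccc3)c(OC)c2)OC(C)=O)OC(C)=O)ccc1OCc1ccccc1 | intermediate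
14 | (3R,5S)-1-(4-hydroxy-3-methoxyphenyl)-7-(4-hydroxy-3,5-dimethoxyphenyl)heptane-3,5-diyl diacetate | COc1cc(CC[C@H](C[C@H](CCc2cc(OC)c(O)c(OC)c2)OC(C)=O)OC(C)=O)ccc1O | target

**Step count and risks**

Total step count: 8. Longest linear sequence: 6 steps (steps 3, 4, 5, 6, 7, 8, from 4-bromo-2,6-dimethoxyphenol).

Steps most likely to fail:

1. Step 6. The base may deprotonate the benzylic OCH2 or the ring instead of the ester α-position, the boronate complex may not migrate completely, or homologation may also occur at the secondary boron. The fallback uses aldol logic, sets out from 2 and 7 and comes back at 12. Alcohol 2 would be oxidised with Dess–Martin periodinane to 3-[4-(benzyloxy)-3-methoxyphenyl]propanal F1. Alkene 7 would be converted by Wacker–Tsuji oxidation (PdCl2, CuCl, O2, DMF/H2O) into 4-[4-(benzyloxy)-3,5-dimethoxyphenyl]butan-2-one F2. Enolisation of F2 on its methyl side with (+)-Ipc2BCl and Et3N and addition to F1 (boron aldol reaction, attack on the si face of the aldehyde) should give (5R)-7-[4-(benzyloxy)-3-methoxyphenyl]-1-[4-(benzyloxy)-3,5-dimethoxyphenyl]-5-hydroxyheptan-3-one F3. Syn-selective Narasaka–Prasad reduction (Et2BOMe, NaBH4, THF/MeOH, −78 °C) would then give 12. Reagent control in this aldol is expected to be only moderate, so 12 would then need enrichment by crystallisation or by chromatography on a chiral phase.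

2. Step 5. Facial selectivity in the insertion step may be insufficient, or the platinum catalyst may be deactivated, so that the boron-bearing stereocentre is formed with poor enantiocontrol. The fallback sets out from 7 and comes back at 8. Cross-metathesis of 7 with vinylboronic acid pinacol ester (second-generation Grubbs catalyst, CH2Cl2, 40 °C) would give 2-{(E)-4-[4-(benzyloxy)-3,5-dimethoxyphenyl]but-1-en-1-yl}-4,4,5,5-tetramethyl-1,3,2-dioxaborolane F4. Enantioselective copper-catalysed protoboration of F4 (CuCl, NaOt-Bu, chiral imidazolinium salt as carbene precursor, B2pin2, MeOH, THF) should place the second boron on the β-carbon and give 8, with the ligand antipode chosen for the (2R) product.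

3. Step 4. β-Hydride elimination and re-insertion on palladium may move the double bond along the chain, or oxidative addition to the electron-rich bromide may be slow. The fallback reverses the polarity of the partners, sets out from 5 and comes back at 7. Bromide 5 would be converted with magnesium turnings in THF into [4-(benzyloxy)-3,5-dimethoxyphenyl]magnesium bromide F5. Alkylation of F5 with 4-bromobut-1-ene under Li2CuCl4 catalysis (Kochi coupling, THF, −10 °C to rt) should give 7.

**Further compounds**

F1 | step 6 | 3-[4-(benzyloxy)-3-methoxyphenyl]propanal | COc1cc(CCC=O)ccc1OCc1ccccc1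
F2 | step 6 | 4-[4-(benzyloxy)-3,5-dimethoxyphenyl]butan-2-one | CC(=O)CCc1cc(OC)c(OCc2ccccc2)c(OC)c1
F3 | step 6 | (5R)-7-[4-(benzyloxy)-3-methoxyphenyl]-1-[4-(benzyloxy)-3,5-dimethoxyphenyl]-5-hydroxyheptan-3-one | COc1cc(CC[C@H](CC(=O)CCc2cc(OC)c(OCc3ccccc3)c(OC)c2)O)ccc1OCc1ccccc1
F4 | step 5 | 2-{(E)-4-[4-(benzyloxy)-3,5-dimethoxyphenyl]but-1-en-1-yl}-4,4,5,5-tetramethyl-1,3,2-dioxaborolane | COc1cc(CC/C=C/B2OC(C)(C)C(C)(C)O2)cc(OC)c1OCc1ccccc1
F5 | step 4 | [4-(benzyloxy)-3,5-dimethoxyphenyl]magnesium bromide | COc1cc([Mg]Br)cc(OC)c1OCc1ccccc1
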